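**Retrosynthetic overview**
1. Numbering: ring A is the δ-lactone O2–C1–C11a–C4a–C4–C3(=O). Ring B is the nine-membered carbocycle C4a–C5–C6–C7–C8–C9–C10–C11–C11a. The side chain C12–C15 sits on C4.
2. The plan rests on C7 of ring B, the only fully substituted stereocentre (CH3, OH, ring methylene C6, oxirane carbon C8). It lies too far from C4a and C11a to be steered by them while ring B is open, so its configuration is copied from a cheap secondary carbinol.
3. Last disconnections: the C8–C9 oxirane (from the Z-alkene, directed by C7–OH), the C13 acetate, and C4=C12 (aldol condensation of the ring A lactone with a preformed C12–C15 epoxy aldehyde).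
4. Ring B is opened at C10–C11 (allylic acetate/vinylstannane coupling) and then at C6–C7. There a lithiated (R,Z)-allylic carbamate (C7–C10) joins a primary pinacol boronate (C6) carried by ring A masked as its methyl acetal, and boron is then exchanged for the C7 hydroxyl.
5. Ring order: ring A first (Evans aldol for C11a, acrylate ring-closing metathesis, trans vinyl conjugate addition for C4a), the side-chain oxirane made separately, ring B second, the C8–C9 oxirane last.

Key step: step 19

Assumption: lactols 16 and 38 are anomeric mixtures (C3 left open in their SMILES); acetals 17–23 and 32–37 form as anomeric mixtures and are named and drawn as the major anomer with axial methoxy (3S), both anomers converging at 39; 51 and 52 are C4/C12 mixtures that converge at 53.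

Step 1
Reactants: 1 (R)-4-benzyl-1,3-oxazolidin-2-one; 2 (E)-but-2-enoyl chloride
Product: 4 (R)-4-benzyl-3-[(E)-but-2-enoyl]-1,3-oxazolidin-2-one, via N-lithio oxazolidinone 3 (not isolated)
Conditions: nBuLi (1.0 equiv), THF, −78 °C; then 2, −78 → 0 °C
Reagents that add atoms: n-butyllithium, [Li]CCCC (lithium stays only in 3)
Why: N-acylation of the lithiated oxazolidinone with an acid chloride is the standard entry to Evans imides and leaves the E-alkene and the auxiliary centre untouched.

Step 2
Reactants: 4 (R)-4-benzyl-3-[(E)-but-2-enoyl]-1,3-oxazolidin-2-one; 5 acetaldehyde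
Product: 7 (R)-4-benzyl-3-[(2R,3S)-3-hydroxy-2-vinylbutanoyl]-1,3-oxazolidin-2-one, via dibutylboron dienolate 6 (not isolated)
Conditions: Bu2BOTf (1.2 equiv), Et3N (1.4 equiv), CH2Cl2, −78 → 0 °C; 5, −78 → 0 °C; then pH 7 buffer, MeOH, 30% H2O2, 0 °C
Reagents that add atoms: dibutylboron triflate, CCCCB(CCCC)OS(=O)(=O)C(F)(F)F (boron group stays only in 6)
Why: In this Evans syn-aldol reaction, soft γ-deprotonation gives the Z(O)-boron dienolate, which reacts at its α-carbon through a Zimmerman–Traxler chair on the face away from the benzyl group, so the (R)-auxiliary sets C11a (2R) and the carbinol centre (3S, erased in step 12).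

Step 3
Reactants: 7 (R)-4-benzyl-3-[(2R,3S)-3-hydroxy-2-vinylbutanoyl]-1,3-oxazolidin-2-one
Product: 8 (R)-4-benzyl-3-[(2R,3S)-3-(tert-butyldimethylsilyloxy)-2-vinylbutanoyl]-1,3-oxazolidin-2-one
Conditions: tBuMe2SiOTf, 2,6-lutidine, CH2Cl2, 0 °C
Reagents that add atoms: tert-butyldimethylsilyl triflate, CC(C)(C)[Si](C)(C)OS(=O)(=O)C(F)(F)F
Why: O-silylation with a silyl triflate and a hindered base protects the secondary alcohol without retro-aldol cleavage or migration of the β,γ-alkene.

Step 4
Reactants: 8 (R)-4-benzyl-3-[(2R,3S)-3-(tert-butyldimethylsilyloxy)-2-vinylbutanoyl]-1,3-oxazolidin-2-one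
Product: 9 (2S,3S)-3-(tert-butyldimethylsilyloxy)-2-vinylbutan-1-ol
Conditions: LiBH4, MeOH (1 equiv), Et2O, 0 °C
Reagents that add atoms: none
Why: Reductive cleavage of the imide by LiBH4 at the exocyclic carbonyl frees the C1 alcohol without deprotonating C11a, and the auxiliary is recovered.

Step 5
Reactants: 9 (2S,3S)-3-(tert-butyldimethylsilyloxy)-2-vinylbutan-1-ol; 10 acryloyl chloride
Product: 11 (2S,3S)-3-(tert-butyldimethylsilyloxy)-2-vinylbutyl acrylate
Conditions: Et3N, DMAP (cat.), CH2Cl2, 0 °C
Reagents that add atoms: none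
Why: This is a plain O-acylation (esterification) of an unhindered primary alcohol and brings in C3 and C4.

Step 6
Reactants: 11 (2S,3S)-3-(tert-butyldimethylsilyloxy)-2-vinylbutyl acrylate
Product: 12 (S)-5-[(S)-1-(tert-butyldimethylsilyloxy)ethyl]-5,6-dihydro-2H-pyran-2-one
Conditions: second-generation Grubbs catalyst (3 mol %), CH2Cl2 (5 mM), reflux
Reagents that add atoms: none
Why: Ring-closing metathesis of an acrylate with a monosubstituted alkene closes the six-membered unsaturated lactone (ring A), driven by loss of ethene and without involving C11a.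

Step 7
Reactants: 12 (S)-5-[(S)-1-(tert-butyldimethylsilyloxy)ethyl]-5,6-dihydro-2H-pyran-2-one; 13 vinylmagnesium bromide
Product: 15 (4S,5S)-5-[(S)-1-(tert-butyldimethylsilyloxy)ethyl]-4-vinyltetrahydro-2H-pyran-2-one, via silyl ketene acetal 14 (not isolated)
Conditions: 13 (1.5 equiv), CuBr·SMe2 (20 mol %), Me3SiCl (2 equiv), THF, −78 °C; then aq. NH4Cl
Reagents that add atoms: chlorotrimethylsilane, C[Si](C)(C)Cl (silyl group stays only in 14)
Why: In this copper-catalysed, Me3SiCl-accelerated conjugate addition the vinyl group attacks C4a anti to the bulky 1-silyloxyethyl group on neighbouring C11a, which should give the trans H-4a/H-11a relationship of the target.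

Step 8
Reactants: 15 (4S,5S)-5-[(S)-1-(tert-butyldimethylsilyloxy)ethyl]-4-vinyltetrahydro-2H-pyran-2-one
Product: 16 (4S,5S)-5-[(S)-1-(tert-butyldimethylsilyloxy)ethyl]-4-vinyltetrahydro-2H-pyran-2-ol (anomers)
Conditions: iBu2AlH (1.1 equiv), CH2Cl2, −78 °C; aq. potassium sodium tartrate work-up
Reagents that add atoms: none
Why: Partial reduction of a lactone with iBu2AlH stops at the stable tetrahedral aluminium lactolate at low temperature.

Step 9
Reactants: 16 lactol
Product: 17 (2S,4S,5S)-5-[(S)-1-(tert-butyldimethylsilyloxy)ethyl]-2-methoxy-4-vinyltetrahydro-2H-pyran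
Conditions: MeOH, pyridinium p-toluenesulfonate (10 mol %), 3 Å sieves, rt
Reagents that add atoms: methanol, CO
Why: Acid-catalysed acetalisation through the ring oxocarbenium ion masks the lactone carbon C3, the anomeric effect favouring axial methoxy, under conditions mild enough for the silyl ether.

Step 10
Reactants: 17 vinyl acetal
Product: 18 (2S,4R,5S)-5-[(S)-1-(tert-butyldimethylsilyloxy)ethyl]-2-methoxy-4-[2-(4,4,5,5-tetramethyl-1,3,2-dioxaborolan-2-yl)ethyl]tetrahydro-2H-pyran
Conditions: pinacolborane (1.3 equiv), [Ir(cod)Cl]2 (1.5 mol %), Ph2PCH2CH2PPh2 (3 mol %), THF, rt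
Reagents that add atoms: pinacolborane, CC1(C)OBOC1(C)C
Why: Iridium-catalysed hydroboration with pinacolborane is anti-Markovnikov on monosubstituted alkenes, and at this stage the vinyl group is the only C=C bond in the molecule.

Step 11
Reactants: 18 silyl ether boronate
Product: 19 (S)-1-{(3S,4R,6S)-6-methoxy-4-[2-(4,4,5,5-tetramethyl-1,3,2-dioxaborolan-2-yl)ethyl]tetrahydro-2H-pyran-3-yl}ethan-1-ol
Conditions: Bu4NF, AcOH (1:1, 3 equiv), THF, rt
Reagents that add atoms: none
Why: In this fluoride-induced desilylation the acetic acid buffer keeps the freed alkoxide off boron, and primary alkyl pinacol boronates tolerate fluoride.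

Step 12
Reactants: 19 secondary alcohol
Product: 20 1-{(3S,4R,6S)-6-methoxy-4-[2-(4,4,5,5-tetramethyl-1,3,2-dioxaborolan-2-yl)ethyl]tetrahydro-2H-pyran-3-yl}ethan-1-one
Conditions: Dess–Martin periodinane, CH2Cl2, 0 °C → rt
Reagents that add atoms: none
Why: Dess–Martin oxidation is close to neutral, spares boronate and acetal, and should not epimerise C11a, whose equatorial acetyl group is in any case the more stable arrangement.

Step 13
Reactants: 20 methyl ketone
Product: 22 1-{(3S,4R,6S)-6-methoxy-4-[2-(4,4,5,5-tetramethyl-1,3,2-dioxaborolan-2-yl)ethyl]tetrahydro-2H-pyran-3-yl}vinyl trifluoromethanesulfonate, via potassium enolate 21 (not isolated)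
Conditions: KN(SiMe3)2 (1.2 equiv), THF, −78 °C; then Comins reagent, −78 °C
Reagents that add atoms: potassium bis(trimethylsilyl)amide, C[Si](C)(C)[N-][Si](C)(C)C.[K+] (potassium stays only in 21); N-(5-chloropyridin-2-yl)bis(trifluoromethanesulfonimide), O=S(=O)(N(c1ccc(Cl)cn1)S(=O)(=O)C(F)(F)F)C(F)(F)F
Why: Kinetic enolisation of a methyl ketone by a bulky amide base occurs at CH3 rather than at the hindered C11a–H (which also avoids retro-oxa-Michael opening), and O-sulfonylation traps the terminal enol triflate.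

Step 14
Reactants: 22 enol triflate
Product: 23 tributyl(1-{(3S,4R,6S)-6-methoxy-4-[2-(4,4,5,5-tetramethyl-1,3,2-dioxaborolan-2-yl)ethyl]tetrahydro-2H-pyran-3-yl}vinyl)stannane
Conditions: (Bu3Sn)2 (1.5 equiv), Pd(PPh3)4 (5 mol %), LiCl (6 equiv), THF, 65 °C
Reagents that add atoms: hexabutylditin, CCCC[Sn](CCCC)(CCCC)[Sn](CCCC)(CCCC)CCCC
Why: Palladium-catalysed stannylation of an enol triflate with a distannane (Stille-type, LiCl-promoted) replaces OTf by SnBu3, and without added base the alkyl boronate does not transmetallate.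

Step 15
Reactants: 24 (R)-but-3-yn-2-ol
Product: 25 (R)-but-3-yn-2-yl N,N-diisopropylcarbamate
Conditions: iPr2NC(O)Cl (1.3 equiv), Et3N, CH2Cl2, reflux
Reagents that add atoms: N,N-diisopropylcarbamoyl chloride, CC(C)N(C(C)C)C(=O)Cl
Why: O-carbamoylation forms only the O–C(=O) bond and so leaves the carbinol stereocentre (future C7) untouched.

Step 16
Reactants: 25 (R)-but-3-yn-2-yl N,N-diisopropylcarbamate; 26 formaldehyde (used as paraformaldehyde)
Product: 28 (R)-5-hydroxypent-3-yn-2-yl N,N-diisopropylcarbamate, via lithium acetylide 27 (not isolated)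
Conditions: nBuLi (1.05 equiv), THF, −78 °C; then 26, −78 °C → rt
Reagents that add atoms: n-butyllithium, [Li]CCCC (lithium stays only in 27)
Why: The terminal alkyne proton is far more acidic than the propargylic C–H, so one equivalent of base gives only the acetylide, whose addition to formaldehyde (hydroxymethylation) brings in C10.

Step 17
Reactants: 28 propargylic alcohol
Product: 29 (R)-5-(tert-butyldimethylsilyloxy)pent-3-yn-2-yl N,N-diisopropylcarbamate
Conditions: tBuMe2SiCl, imidazole, CH2Cl2, rt
Reagents that add atoms: tert-butyldimethylsilyl chloride, CC(C)(C)[Si](C)(C)Cl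
Why: Standard silylation of a primary alcohol gives an ether that is a poor leaving group and is inert to alkyllithium at low temperature.

Step 18
Reactants: 29 alkynyl carbamate
Product: 30 (R,Z)-5-(tert-butyldimethylsilyloxy)pent-3-en-2-yl N,N-diisopropylcarbamate
Conditions: H2 (1 atm), Pd/CaCO3 poisoned with Pb(OAc)2 (Lindlar catalyst), quinoline, EtOAc, rt
Reagents that add atoms: none
Why: Lindlar semihydrogenation delivers both hydrogens to one face of the alkyne on the poisoned palladium surface and stops at the Z-alkene C8=C9.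

Step 19
Reactants: 30 (R,Z)-5-(tert-butyldimethylsilyloxy)pent-3-en-2-yl N,N-diisopropylcarbamate; 23 stannyl boronate
Product: 34 (S,Z)-1-(tert-butyldimethylsilyloxy)-4-methyl-6-{(2S,4R,5S)-2-methoxy-5-[1-(tributylstannyl)vinyl]tetrahydro-2H-pyran-4-yl}hex-2-en-4-ol, via lithiated carbamate 31 (not isolated), via boronate complex 32 (not isolated), via tertiary allylic boronic ester 33 (not isolated)
Conditions: 30 (1.3 equiv), sBuLi (1.25 equiv), TMEDA (1.3 equiv), Et2O, −78 °C, 20 min; 23 (1.0 equiv) in Et2O, −78 °C, 1 h; → rt; then THF, 2 M NaOH, 30% H2O2, 0 °C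
Reagents that add atoms: hydrogen peroxide, OO (oxygen of the C7 hydroxyl); sec-butyllithium, CCC(C)[Li] (lithium stays only in 31 and 32)
Why: Carbamate-directed deprotonation of 30 by sBuLi/TMEDA removes H-7 with retention and gives the chelated, configurationally stable α-oxy allyllithium 31, which adds to the vacant orbital on boron of 23 with retention to give boronate complex 32. On warming, the C6 methylene shifts from boron to C7 antiperiplanar to the leaving carbamate (stereospecific 1,2-metallate rearrangement, inversion at C7), and basic peroxide then exchanges boron in 33 for hydroxyl with retention, so the C6–C7 and C7–O bonds form in one flask and no ring is closed. The closest known reaction type is the lithiation–borylation of enantioenriched secondary allylic carbamates with alkyl pinacol boronates to give tertiary allylic boronic esters and alcohols. The single new stereocentre C7 is controlled only by the (R)-centre of 30 (net replacement of H by C6 with retention, hence 7S) and is independent of C4a and C11a. The step needs α- rather than γ-borylation, survival of the Z-alkene and no 1,4-loss of silanolate; lithium is held at C7 by the carbamate carbonyl, the γ-carbon C9 is substituted, the allyllithium geometry is frozen at −78 °C, and silanolate is a poor leaving group. With ring A as an acetal, 23 offers boron as its only electrophilic site, the slight excess of 30 over sBuLi leaves no free alkyllithium for tin–lithium exchange, and the vinylstannane should tolerate the short basic peroxide treatment.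

Step 20
Reactants: 34 silyl ether
Product: 35 (S,Z)-4-methyl-6-{(2S,4R,5S)-2-methoxy-5-[1-(tributylstannyl)vinyl]tetrahydro-2H-pyran-4-yl}hex-2-ene-1,4-diol
Conditions: Bu4NF (1.2 equiv), THF, 0 °C
Reagents that add atoms: none
Why: Fluoride cleaves the primary allylic silyl ether, while vinylstannane, acetal and tertiary alcohol are inert to Bu4NF.

Step 21
Reactants: 35 diol
Product: 36 (S,Z)-4-hydroxy-4-methyl-6-{(2S,4R,5S)-2-methoxy-5-[1-(tributylstannyl)vinyl]tetrahydro-2H-pyran-4-yl}hex-2-en-1-yl acetate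
Conditions: Ac2O (1.1 equiv), pyridine, CH2Cl2, 0 °C
Reagents that add atoms: acetic anhydride, CC(=O)OC(C)=O
Why: Chemoselective acetylation takes the primary allylic C10–OH and leaves the tertiary C7–OH, and an acetate is chosen because its later ionisation releases no alkoxide base beside the free C7–OH.

Step 22
Reactants: 36 allylic acetate/vinylstannane
Product: 37 (3S,4aR,7S,11aR,8Z)-3-methoxy-7-methyl-11-methylene-1,3,4,4a,5,6,7,10,11,11a-decahydrocyclonona[c]pyran-7-ol
Conditions: Pd2(dba)3·CHCl3 (10 mol %), AsPh3 (40 mol %), LiCl (5 equiv), DMF, 45 °C, slow addition of 36 to a final 1 mM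
Reagents that add atoms: none
Why: In this intramolecular Stille-type allyl–vinyl coupling, zerovalent palladium ionises the acetate to an η3-allyl complex, and LiCl-assisted transmetallation from tin followed by reductive elimination at the open terminus C10 (C8 is shielded by quaternary C7) closes nine-membered ring B, high dilution holding back dimers and ring strain favouring the Z-alkene.

Step 23
Reactants: 37 bicyclic acetal
Product: 38 (4aR,7S,11aR,8Z)-7-methyl-11-methylene-1,3,4,4a,5,6,7,10,11,11a-decahydrocyclonona[c]pyran-3,7-diol (anomers)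
Conditions: AcOH–THF–H2O (3:1:1), 40 °C
Reagents that add atoms: water, O
Why: This acid-catalysed acetal hydrolysis uses the mild conditions known for tetrahydropyranyl ethers, under which the unsubstituted 2-alkoxytetrahydropyran ionises far faster than the tertiary allylic alcohol.

Step 24
Reactants: 38 lactol
Product: 39 (4aR,7S,11aR,8Z)-7-hydroxy-7-methyl-11-methylene-4,4a,5,6,7,10,11,11a-octahydrocyclonona[c]pyran-3(1H)-one
Conditions: Pr4N[RuO4] (5 mol %), N-methylmorpholine N-oxide (1.5 equiv), 4 Å sieves, CH2Cl2, rt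
Reagents that add atoms: none
Why: Ley–Griffith oxidation converts the lactol into the lactone, and the tertiary alcohol and both alkenes are not substrates for the perruthenate.

Step 25
Reactants: 40 (S)-2,2-dimethyl-1,3-dioxolane-4-carbaldehyde; 41 isopropyltriphenylphosphonium iodide
Product: 43 (R)-2,2-dimethyl-4-(2-methylprop-1-en-1-yl)-1,3-dioxolane, via isopropylidene ylide 42 (not isolated)
Conditions: 41, nBuLi, THF, 0 °C; then 40, −78 °C → rt
Reagents that add atoms: none
Why: Wittig olefination with the non-stabilised ylide at low temperature builds C14=C15 without epimerising the α-alkoxy aldehyde, so C13 comes from the chiral pool.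

Step 26
Reactants: 43 acetonide
Product: 44 (R)-4-methylpent-3-ene-1,2-diol
Conditions: AcOH–H2O (4:1), rt
Reagents that add atoms: none
Why: Mild acid hydrolysis removes the acetonide under conditions too weak to ionise the allylic C13–O bond.

Step 27
Reactants: 44 diol
Product: 45 (R)-4-methyl-1-(triethylsilyloxy)pent-3-en-2-ol
Conditions: Et3SiCl (1.0 equiv), imidazole, CH2Cl2, −40 °C
Reagents that add atoms: chlorotriethylsilane, CC[Si](Cl)(CC)CC
Why: Selective silylation of the primary over the secondary alcohol leaves the allylic C13–OH as the only directing group for the next step.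

Step 28
Reactants: 45 allylic alcohol
Product: 46 (S)-1-[(R)-3,3-dimethyloxiran-2-yl]-2-(triethylsilyloxy)ethan-1-ol
Conditions: mCPBA, CH2Cl2/aq. pH 7 phosphate buffer, 0 °C
Reagents that add atoms: 3-chloroperbenzoic acid, O=C(OO)c1cccc(Cl)c1
Why: In this hydroxyl-directed peracid epoxidation (Henbest effect), 1,3-allylic strain with the cis-methyl group holds H-13 in the alkene plane and the hydrogen bond from C13–OH delivers oxygen to one face, which should give the threo epoxy alcohol with 14R.

Step 29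
Reactants: 46 epoxy alcohol
Product: 47 tert-butyl{(S)-1-[(R)-3,3-dimethyloxiran-2-yl]-2-(triethylsilyloxy)ethoxy}dimethylsilane
Conditions: tBuMe2SiCl, imidazole, DMF, rt
Reagents that add atoms: tert-butyldimethylsilyl chloride, CC(C)(C)[Si](C)(C)Cl
Why: Silylation with the silyl chloride (not the Lewis-acidic triflate, which could open the oxirane) puts a migration-resistant group on O-13.

Step 30
Reactants: 47 bis-silyl ether
Product: 49 (R)-2-(tert-butyldimethylsilyloxy)-2-[(R)-3,3-dimethyloxiran-2-yl]acetaldehyde, via alkoxysulfonium chloride 48 (not isolated)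
Conditions: (COCl)2 (4 equiv), DMSO (8 equiv), CH2Cl2, −78 → −40 °C; then Et3N, −78 → 0 °C
Reagents that add atoms: dimethyl sulfoxide, CS(C)=O, and oxalyl chloride, O=C(Cl)C(=O)Cl (their atoms stay only in 48)
Why: Under Swern conditions activated DMSO attacks the unhindered primary triethylsilyl ether oxygen and oxidises it directly to the aldehyde, a known selective reaction that leaves the secondary silyl ether and the oxirane in place.

Step 31
Reactants: 39 hydroxy lactone; 49 epoxy aldehyde
Product: 51 aldol adduct, 4-{(2S)-2-(tert-butyldimethylsilyloxy)-2-[(R)-3,3-dimethyloxiran-2-yl]-1-hydroxyethyl} derivative of 39, via dilithiated lactone 50 (not isolated)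
Conditions: LiN(iPr)2 (2.3 equiv), THF, −78 °C; 49 (1.5 equiv), −78 °C; AcOH quench at −78 °C
Reagents that add atoms: lithium diisopropylamide, CC(C)[N-]C(C)C.[Li+] (lithium stays only in 50)
Why: In this aldol addition of a lithium lactone enolate one equivalent of base is consumed by C7–OH, the cold quench forestalls O-to-O silyl migration, and the new centres C4 and C12 are erased in the next step.

Step 32
Reactants: 51 aldol adduct
Product: 53 (4E,4aS,7S,11aR,8Z)-4-{(2S)-2-(tert-butyldimethylsilyloxy)-2-[(R)-3,3-dimethyloxiran-2-yl]ethylidene}-7-hydroxy-7-methyl-11-methylene-4,4a,5,6,7,10,11,11a-octahydrocyclonona[c]pyran-3(1H)-one, via C12 acetate 52 (not isolated)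
Conditions: Ac2O (1.5 equiv), Et3N, DMAP (cat.), CH2Cl2, 0 °C; then DBU (2 equiv), 0 °C → rt
Reagents that add atoms: acetic anhydride, CC(=O)OC(C)=O (acetyl stays only in 52)
Why: Acetylation takes only the secondary aldol hydroxyl, and E1cB elimination with DBU should give the conjugated alkylidene lactone as the more stable E isomer, with C13 anti to the C3 carbonyl.

Step 33
Reactants: 53 silyl ether
Product: 54 C13 alcohol (53 with free 13S hydroxyl)
Conditions: Bu4NF, AcOH (1:1, 3 equiv), THF, rt
Reagents that add atoms: none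
Why: Acetic-acid-buffered fluoride desilylation avoids both acid opening of the trisubstituted oxirane and alkoxide-driven Payne rearrangement.

Step 34
Reactants: 54 diol
Product: 55 C13 acetate (8,9-alkene precursor of the target)
Conditions: Ac2O, pyridine, DMAP (cat.), CH2Cl2, 0 °C
Reagents that add atoms: acetic anhydride, CC(=O)OC(C)=O
Why: Selective acetylation esterifies the secondary allylic C13–OH, while the tertiary C7–OH stays free under these mild conditions.

Step 35
Reactants: 55 dienyl alcohol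
Product: 56 target CNP0113449.2, (4E,4aS,7S,8R,9R,11aR,13S,14R)-13-acetoxy-8,9:14,15-diepoxy-7-hydroxy xenicane lactone
Conditions: VO(acac)2 (5 mol %), tBuOOH (1.5 equiv, decane), CH2Cl2, 0 °C
Reagents that add atoms: tert-butyl hydroperoxide, CC(C)(C)OO
Why: In this vanadium-catalysed hydroxyl-directed epoxidation the peroxide bound to the vanadium alkoxide of C7–OH reaches only the adjacent Z-alkene and adds on the face syn to the hydroxyl, as known for medium-ring cycloalkenols, which should set 8R,9R and leave the remote C11 methylene and the electron-poor C4=C12 untouched.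

**Compound list**
1 | (R)-4-benzyl-1,3-oxazolidin-2-one | O=C1N[C@H](Cc2ccccc2)CO1 | starting material
2 | (E)-but-2-enoyl chloride | C/C=C/C(=O)Cl | starting material
3 | N-lithio derivative of 1 | [Li]N1[C@H](Cc2ccccc2)COC1=O | intermediate
4 | (R)-4-benzyl-3-[(E)-but-2-enoyl]-1,3-oxazolidin-2-one | C/C=C/C(=O)N1[C@H](Cc2ccccc2)COC1=O | intermediate
5 | acetaldehyde | CC=O | starting material
6 | Z(O)-dibutylboron dienolate of 4 | C=C/C=C(OB(CCCC)CCCC)/N1[C@H](Cc2ccccc2)COC1=O | intermediate
7 | (R)-4-benzyl-3-[(2R,3S)-3-hydroxy-2-vinylbutanoyl]-1,3-oxazolidin-2-one | O=C1OC[C@@H](Cc2ccccc2)N1C(=O)[C@H](C=C)[C@H](C)O | intermediate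
8 | tert-butyldimethylsilyl ether of 7 | O=C1OC[C@@H](Cc2ccccc2)N1C(=O)[C@H](C=C)[C@H](C)O[Si](C)(C)C(C)(C)C | intermediate
9 | (2S,3S)-3-(tert-butyldimethylsilyloxy)-2-vinylbutan-1-ol | OC[C@H](C=C)[C@H](C)O[Si](C)(C)C(C)(C)C | intermediate
10 | acryloyl chloride | C=CC(=O)Cl | starting material
11 | (2S,3S)-3-(tert-butyldimethylsilyloxy)-2-vinylbutyl acrylate | C=CC(=O)OC[C@H](C=C)[C@H](C)O[Si](C)(C)C(C)(C)C | intermediate
12 | (S)-5-[(S)-1-(tert-butyldimethylsilyloxy)ethyl]-5,6-dihydro-2H-pyran-2-one | O=C1C=C[C@@H](CO1)[C@H](C)O[Si](C)(C)C(C)(C)C | intermediate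
13 | vinylmagnesium bromide | C=C[Mg]Br | starting material
14 | trimethylsilyl ketene acetal of 15 (ring centres as in 15) | C[Si](C)(C)OC1=C[C@@H](C=C)[C@@H](CO1)[C@H](C)O[Si](C)(C)C(C)(C)C | intermediate
15 | (4S,5S)-5-[(S)-1-(tert-butyldimethylsilyloxy)ethyl]-4-vinyltetrahydro-2H-pyran-2-one | O=C1C[C@@H](C=C)[C@@H](CO1)[C@H](C)O[Si](C)(C)C(C)(C)C | intermediate
16 | lactol of 15 (anomers) | OC1C[C@@H](C=C)[C@@H](CO1)[C@H](C)O[Si](C)(C)C(C)(C)C | intermediate
17 | (2S,4S,5S)-5-[(S)-1-(tert-butyldimethylsilyloxy)ethyl]-2-methoxy-4-vinyltetrahydro-2H-pyran | CO[C@@H]1C[C@@H](C=C)[C@@H](CO1)[C@H](C)O[Si](C)(C)C(C)(C)C | intermediate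
18 | (2S,4R,5S)-pinacol boronate from 17 | CO[C@@H]1C[C@@H](CCB2OC(C)(C)C(C)(C)O2)[C@@H](CO1)[C@H](C)O[Si](C)(C)C(C)(C)C | intermediate
19 | secondary alcohol from 18 | CO[C@@H]1C[C@@H](CCB2OC(C)(C)C(C)(C)O2)[C@@H](CO1)[C@H](C)O | intermediate
20 | methyl ketone (3S,4R,6S) | CO[C@@H]1C[C@@H](CCB2OC(C)(C)C(C)(C)O2)[C@@H](CO1)C(C)=O | intermediate
21 | terminal potassium enolate of 20 | CO[C@@H]1C[C@@H](CCB2OC(C)(C)C(C)(C)O2)[C@@H](CO1)C(=C)O[K] | intermediate
22 | enol triflate of 20 | CO[C@@H]1C[C@@H](CCB2OC(C)(C)C(C)(C)O2)[C@@H](CO1)C(=C)OS(=O)(=O)C(F)(F)F | intermediate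
23 | masked-lactone primary pinacol boronate bearing the C11 vinylstannane | CO[C@@H]1C[C@@H](CCB2OC(C)(C)C(C)(C)O2)[C@@H](CO1)C(=C)[Sn](CCCC)(CCCC)CCCC | intermediate
24 | (R)-but-3-yn-2-ol | C[C@@H](O)C#C | starting material
25 | (R)-but-3-yn-2-yl N,N-diisopropylcarbamate | C[C@@H](OC(=O)N(C(C)C)C(C)C)C#C | intermediate
26 | formaldehyde (as paraformaldehyde) | C=O | starting material
27 | lithium acetylide of 25 | C[C@@H](OC(=O)N(C(C)C)C(C)C)C#C[Li] | intermediate
28 | (R)-5-hydroxypent-3-yn-2-yl N,N-diisopropylcarbamate | C[C@@H](OC(=O)N(C(C)C)C(C)C)C#CCO | intermediate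
29 | (R)-5-(tert-butyldimethylsilyloxy)pent-3-yn-2-yl N,N-diisopropylcarbamate | C[C@@H](OC(=O)N(C(C)C)C(C)C)C#CCO[Si](C)(C)C(C)(C)C | intermediate
30 | (R,Z)-5-(tert-butyldimethylsilyloxy)pent-3-en-2-yl N,N-diisopropylcarbamate | C[C@@H](OC(=O)N(C(C)C)C(C)C)/C=C\CO[Si](C)(C)C(C)(C)C | intermediate
31 | C7-lithiated carbamate (Li in place of H, retention) | C[C@@]([Li])(OC(=O)N(C(C)C)C(C)C)/C=C\CO[Si](C)(C)C(C)(C)C | intermediate
32 | lithium boronate complex of 31 and 23 | CO[C@@H]1C[C@@H](CC[B-]2(OC(C)(C)C(C)(C)O2)[C@](C)(OC(=O)N(C(C)C)C(C)C)/C=C\CO[Si](C)(C)C(C)(C)C)[C@@H](CO1)C(=C)[Sn](CCCC)(CCCC)CCCC.[Li+] | intermediate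
33 | tertiary Z-allylic pinacol boronic ester (boron where 34 carries OH) | CO[C@@H]1C[C@@H](CC[C@](C)(B2OC(C)(C)C(C)(C)O2)/C=C\CO[Si](C)(C)C(C)(C)C)[C@@H](CO1)C(=C)[Sn](CCCC)(CCCC)CCCC | intermediate
34 | open-chain tertiary Z-allylic alcohol (7S) | CO[C@@H]1C[C@@H](CC[C@](C)(O)/C=C\CO[Si](C)(C)C(C)(C)C)[C@@H](CO1)C(=C)[Sn](CCCC)(CCCC)CCCC | intermediate
35 | Z-ene-1,4-diol from 34 | CO[C@@H]1C[C@@H](CC[C@](C)(O)/C=C\CO)[C@@H](CO1)C(=C)[Sn](CCCC)(CCCC)CCCC | intermediate
36 | C10 allylic acetate | CO[C@@H]1C[C@@H](CC[C@](C)(O)/C=C\COC(C)=O)[C@@H](CO1)C(=C)[Sn](CCCC)(CCCC)CCCC | intermediate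
37 | bicyclic methyl acetal (3S,4aR,7S,11aR,8Z) | C=C1C/C=C\[C@@](C)(O)CC[C@@H]2C[C@@H](OC)OC[C@@H]12 | intermediate
38 | bicyclic lactol (anomers) | C=C1C/C=C\[C@@](C)(O)CC[C@@H]2CC(O)OC[C@@H]12 | intermediate
39 | bicyclic hydroxy lactone (4aR,7S,11aR,8Z) | C=C1C/C=C\[C@@](C)(O)CC[C@@H]2CC(=O)OC[C@@H]12 | intermediate
40 | (S)-2,2-dimethyl-1,3-dioxolane-4-carbaldehyde | O=C[C@@H]1COC(C)(C)O1 | starting material
41 | isopropyltriphenylphosphonium iodide | CC(C)[P+](c1ccccc1)(c1ccccc1)c1ccccc1.[I-] | starting material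
42 | isopropylidenetriphenylphosphorane | CC(C)=P(c1ccccc1)(c1ccccc1)c1ccccc1 | intermediate
43 | (R)-2,2-dimethyl-4-(2-methylprop-1-en-1-yl)-1,3-dioxolane | CC(C)=C[C@@H]1COC(C)(C)O1 | intermediate
44 | (R)-4-methylpent-3-ene-1,2-diol | CC(C)=C[C@@H](O)CO | intermediate
45 | (R)-4-methyl-1-(triethylsilyloxy)pent-3-en-2-ol | CC(C)=C[C@@H](O)CO[Si](CC)(CC)CC | intermediate
46 | (S)-1-[(R)-3,3-dimethyloxiran-2-yl]-2-(triethylsilyloxy)ethan-1-ol | CC[Si](CC)(CC)OC[C@H](O)[C@H]1OC1(C)C | intermediate
47 | O-13 tert-butyldimethylsilyl, O-12 triethylsilyl ether of the epoxy diol | CC[Si](CC)(CC)OC[C@H](O[Si](C)(C)C(C)(C)C)[C@H]1OC1(C)C | intermediate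
48 | C12 alkoxydimethylsulfonium chloride | C[S+](C)OC[C@H](O[Si](C)(C)C(C)(C)C)[C@H]1OC1(C)C.[Cl-] | intermediate
49 | (R)-2-(tert-butyldimethylsilyloxy)-2-[(R)-3,3-dimethyloxiran-2-yl]acetaldehyde | O=C[C@H](O[Si](C)(C)C(C)(C)C)[C@H]1OC1(C)C | intermediate
50 | C7 lithium alkoxide/lithium enolate of 39 | C=C1C/C=C\[C@@](C)(O[Li])CC[C@@H]2C=C(O[Li])OC[C@@H]12 | intermediate
51 | aldol adduct (C4/C12 mixture) | C=C1C/C=C\[C@@](C)(O)CC[C@@H]2C(C(O)[C@H](O[Si](C)(C)C(C)(C)C)[C@H]3OC3(C)C)C(=O)OC[C@@H]12 | intermediate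
52 | C12 acetate of 51 | C=C1C/C=C\[C@@](C)(O)CC[C@@H]2C(C(OC(C)=O)[C@H](O[Si](C)(C)C(C)(C)C)[C@H]3OC3(C)C)C(=O)OC[C@@H]12 | intermediate
53 | (4E)-alkylidene lactone, O-13 silyl ether | C=C1C/C=C\[C@@](C)(O)CC[C@@H]2/C(=C\[C@H](O[Si](C)(C)C(C)(C)C)[C@H]3OC3(C)C)C(=O)OC[C@@H]12 | intermediate
54 | (4E)-alkylidene lactone, free 13S alcohol | C=C1C/C=C\[C@@](C)(O)CC[C@@H]2/C(=C\[C@H](O)[C@H]3OC3(C)C)C(=O)OC[C@@H]12 | intermediate
55 | 13-acetate with C8=C9 Z-alkene | C=C1C/C=C\[C@@](C)(O)CC[C@@H]2/C(=C\[C@H](OC(C)=O)[C@H]3OC3(C)C)C(=O)OC[C@@H]12 | intermediate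
56 | CNP0113449.2 | C=C1C[C@H]2O[C@H]2[C@@](C)(O)CC[C@@H]2/C(=C\[C@H](OC(C)=O)[C@H]3OC3(C)C)C(=O)OC[C@@H]12 | target

**Step count**
Total: 35 steps. Longest linear sequence: 25 steps (steps 1–14, 19–24, 31–35).

**Steps most likely to fail**
1) Step 22. Intermolecular coupling to oligomers may outrun closure of the strained nine-membered ring. So may syn–anti isomerisation of the η3-allyl unit with loss of the Z geometry, O-allylation by C7–OH, or protodestannylation. The fallback sets out from 34 and comes back at 37, replacing steps 20–22 by a metathesis closure at C8=C9. Intermolecular Stille coupling of 34 with allyl bromide (Pd2(dba)3·CHCl3, AsPh3, THF) gives the allylated triene F1, in which C9 and C10 come from the allyl group. Ring-closing metathesis follows with the second-generation Hoveyda–Grubbs catalyst in dilute toluene. It starts at the terminal allyl alkene, closes onto the internal Z-alkene at C8, expels the silyloxymethyl-bearing alkene end, and should give 37, ring strain again favouring the Z-alkene.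

2) Step 19. Borylation at the γ-carbon, erosion of the alkene geometry, 1,4-loss of silanolate from the allyllithium, reversal of boronate formation before migration, or tin–lithium exchange would lower yield or stereochemical fidelity. The fallback sets out from 23 and comes back at 35, and it sets C7 by reagent control.
- Oxidation of 23 with NaBO3·4H2O gives the primary alcohol F2.
- Dess–Martin oxidation gives the C6 aldehyde F3.
- Wittig reaction with Ph3P=C(CH3)CO2Et gives the (E)-2-methyl enoate F4, which iBu2AlH reduces to the allylic alcohol F5.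
- Sharpless asymmetric epoxidation (Ti(OiPr)4, D-(−)-diethyl tartrate, tBuOOH) gives the (6R,7R)-epoxy alcohol F6.
- LiAlH4 opens F6 at the less hindered C6 to give the 7,8-diol F7 with the tertiary hydroxyl in the 7S configuration.
- SO3·pyridine/DMSO oxidation gives the α-hydroxy aldehyde F8.
- Still–Gennari olefination gives the Z-enoate F9, which lactonises in the flask to the butenolide F10.
- Reduction of F10 with excess iBu2AlH gives the Z-enediol 35.

3) Step 32. The elimination may give E/Z mixtures. DBU may also remove the vinylogous proton H-13 of the product with opening of the side-chain oxirane, and slow acetylation of C7–OH may interfere. The fallback sets out from 39 and comes back at 54, replacing aldol/elimination by a Horner–Wadsworth–Emmons olefination under weakly basic conditions.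
- Et3SiOTf/2,6-lutidine converts 39 into the C7 triethylsilyl ether F11.
- LiN(iPr)2 followed by ClP(O)(OEt)2 gives the ketene acetal phosphate F12.
- A second portion of LiN(iPr)2 shifts phosphorus from O to C4 and gives the α-diethylphosphono lactone F13.
- Olefination of 49 with F13 under Masamune–Roush conditions (LiCl, DBU, MeCN) should give the bis-silylated (4E)-alkylidene lactone F14.
- Bu4NF/AcOH removes both silyl groups and gives 54.

Further compounds
F1 | step 22 | allylated triene (34 with allyl in place of SnBu3) | CO[C@@H]1C[C@@H](CC[C@](C)(O)/C=C\CO[Si](C)(C)C(C)(C)C)[C@@H](CO1)C(=C)CC=C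
F2 | step 19 | primary alcohol (C6–OH) from 23 | CO[C@@H]1C[C@@H](CCO)[C@@H](CO1)C(=C)[Sn](CCCC)(CCCC)CCCC
F3 | step 19 | C6 aldehyde | CO[C@@H]1C[C@@H](CC=O)[C@@H](CO1)C(=C)[Sn](CCCC)(CCCC)CCCC
F4 | step 19 | ethyl (E)-2-methyl enoate (C6=C7) | CO[C@@H]1C[C@@H](C/C=C(\C)C(=O)OCC)[C@@H](CO1)C(=C)[Sn](CCCC)(CCCC)CCCC
F5 | step 19 | (E)-allylic alcohol (C8–OH) | CO[C@@H]1C[C@@H](C/C=C(\C)CO)[C@@H](CO1)C(=C)[Sn](CCCC)(CCCC)CCCC
F6 | step 19 | (6R,7R)-epoxy alcohol | CO[C@@H]1C[C@@H](C[C@H]2O[C@]2(C)CO)[C@@H](CO1)C(=C)[Sn](CCCC)(CCCC)CCCC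
F7 | step 19 | (7S)-7,8-diol | CO[C@@H]1C[C@@H](CC[C@](C)(O)CO)[C@@H](CO1)C(=C)[Sn](CCCC)(CCCC)CCCC
F8 | step 19 | α-hydroxy aldehyde (C8) | CO[C@@H]1C[C@@H](CC[C@](C)(O)C=O)[C@@H](CO1)C(=C)[Sn](CCCC)(CCCC)CCCC
F9 | step 19 | methyl Z-enoate (C8=C9) | CO[C@@H]1C[C@@H](CC[C@](C)(O)/C=C\C(=O)OC)[C@@H](CO1)C(=C)[Sn](CCCC)(CCCC)CCCC
F10 | step 19 | 5,5-disubstituted butenolide | CO[C@@H]1C[C@@H](CC[C@@]2(C)C=CC(=O)O2)[C@@H](CO1)C(=C)[Sn](CCCC)(CCCC)CCCC
F11 | step 32 | C7 triethylsilyl ether of 39 | C=C1C/C=C\[C@@](C)(O[Si](CC)(CC)CC)CC[C@@H]2CC(=O)OC[C@@H]12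
F12 | step 32 | ketene acetal diethyl phosphate | C=C1C/C=C\[C@@](C)(O[Si](CC)(CC)CC)CC[C@@H]2C=C(OP(=O)(OCC)OCC)OC[C@@H]12
F13 | step 32 | α-diethylphosphono lactone (C4 epimers) | C=C1C/C=C\[C@@](C)(O[Si](CC)(CC)CC)CC[C@@H]2C(P(=O)(OCC)OCC)C(=O)OC[C@@H]12
F14 | step 32 | bis-silylated (4E)-alkylidene lactone | C=C1C/C=C\[C@@](C)(O[Si](CC)(CC)CC)CC[C@@H]2/C(=C\[C@H](O[Si](C)(C)C(C)(C)C)[C@H]3OC3(C)C)C(=O)OC[C@@H]12
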